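The millimolar-hour, [partner] times time, is the unit of the trial reckoning below, which can hold for a flask only as far as its steps go with partner.

all flasks: substrate 20 mM
- red: partner 23 mM; run made earlier
- amber: partner 220 mM; run made earlier
- dusk: partner 40.0 mM; time 3.0 h
- noon: partner 80.0 mM; time 3.0 h
- spring: partner 150 mM; time 3.0 h
- dawn: partner 300 mM; time 3.0 h

- red (time / min: double product / %): 20.0: 0.1; 40.0: 2.4; 50.0: 1.8; 80.0: 3.7; 90.0: 4.2
- amber (time / min: double product / %): 8.00: 6.9; 25.0: 31.8; 40.0: 47.6; 60.0: 57.3; 90.0: 54.7

(readings scatter by 0.5 percentage points)

- amount of double product at the end, in percent of the substrate charged for dusk, noon, spring, dawn, in this order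
- the shape of the row from first to last (hardly changes / falls, then rises / rises all the way / falls all the way / rises, then falls)

- the numbers in the tables scatter with a standard deviation of 0.5 percentage points
- "hardly changes" means that all values lie within two and a half points (for a concentration: within two and a half percent of the largest)

The amber run's highest reading of double product, 57.3% at 60.0 min, stands above its neighbours, so double product passes a maximum there, as far as the spacing of the readings shows. Amber holds 11.0 times as much partner as substrate, which makes any step in partner pseudo-first-order, so this reckoning, assuming that the making and the loss of double product both go with partner, takes the peak dose, charged [partner] times time of the maximum, 220 mM·h, and divides it by each charge to get a peak time. For the red run that gives 9.57 h, longer than its 90.0 min, and red is still rising at 4.2%.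

Against 3.0 h, the peak times are 5.50 h for dusk, 2.75 h for noon, 1.47 h for spring and 0.733 h for dawn. This reckoning therefore expects a row that rises, then falls, with its top near 73.3 mM.

The forecast, reading that “double product is itself being consumed”, gives 32%, 57%, 50% and 18%, and the shape rises, then falls.

The flasks give 17.1%, 34.7%, 37.1% and 23.3%, and the shape rises, then falls.

    substrate + partner → first product (k = 0.00571 M⁻¹ s⁻¹)
    substrate + first product → side product (k = 0.00245 M⁻¹ s⁻¹)
    partner + first product → double product (k = 0.00306 M⁻¹ s⁻¹)
    double product ⇌ isomer of the product (K = 17.8, k = 1.11 × 10⁻⁴ s⁻¹)
    partner + double product → triple product (k = 2.20 × 10⁻⁴ M⁻¹ s⁻¹)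

The row turns at 120 mM, higher than the 73.3 mM from the peak dose. In noon at 3.00 h, isomer of the product stands at 28.7% beside double product at 34.7%, and in dusk the forward half-life to the isomer, 1.7 h, is shorter than the 22 h to triple product. Dusk's peak time of 5.50 h lies beyond its end, where double product is made, net, 1.22 times as fast as it is used up. Spring at 3.00 h and dawn at 1.50 h have had the same charged dose, 450 mM·h, yet spring holds 37.1% double product, less than dawn's 52.3%.

(Readings and results are calculated for an exercise, noise included.)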